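**Retrosynthetic overview**

1. The target is a 4,5-trans α-methylene paraconic acid (lactone locants: O1, C2 carbonyl, C3 methylene-bearing, C4 carboxyl-bearing, C5 chain-bearing). Its only ring, the oxolan-2-one, is closed in a single step (step 4); no other ring is formed before or after.
2. Key disconnection: the lactone O1–C5 and C3–C4 bonds, by a formal (3+2) annulation of (E)-3-chloroacrylic acid (O1, C2, C3 and the CH2Cl that becomes the exocyclic CH2) with the anisyl alkene 5 (C4=C5 carrying the 13-acetoxytridecyl chain).
3. Enabling feature: the p-anisyl-conjugated C4=C5 double bond of 5. This electron-rich styrene π-system is oxidised to a radical cation, takes the carboxyl oxygen at C5 and leaves a benzylic C4 radical for 5-exo closure of the oxolan-2-one ring; the anisyl ring is the latent C4 carboxyl.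
4. After the annulation, oxidative degradation of the anisyl ring gives the C4–CO2H, and dehydrochlorination reveals the C3=CH2 last.
5. Alkene 5 comes from 1,14-tetradecanediol by monoacetylation, oxidation and Horner–Wadsworth–Emmons olefination.

Key step: step 4

Remark on the chemistry: the CH2Cl-bearing C3 centre of 7, 8 and 9 forms as a mixture of epimers and is left undefined in names and SMILES, because it becomes sp2 in step 6.

**Step 1**
Reactants: 1 1,14-tetradecanediol
Product: 2 14-hydroxytetradecyl acetate
Conditions: Ac2O (0.9 equiv, slow addition), DMAP (cat.), pyridine/THF, 0 °C to rt; unreacted 1 recycled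
Reagents that add atoms: acetic anhydride CC(=O)OC(C)=O
Why: Statistical mono-O-acylation of a symmetrical diol (nucleophilic acyl substitution) should give the monoacetate as the main product, separable from diol and diacetate; no stereocentre is formed.

**Step 2**
Reactants: 2 14-hydroxytetradecyl acetate
Product: 3 14-oxotetradecyl acetate
Conditions: TEMPO (10 mol%), PhI(OAc)2 (1.1 equiv), CH2Cl2, rt
Reagents that add atoms: none
Why: Oxoammonium (TEMPO/hypervalent iodine) oxidation of a primary alcohol should stop at the aldehyde and leave the acetate untouched.

**Step 3**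
Reactants: 3 14-oxotetradecyl acetate; 4 diethyl (4-methoxybenzyl)phosphonate
Product: 5 (E)-15-(4-methoxyphenyl)pentadec-14-en-1-yl acetate
Conditions: 4, KHMDS (1.05 equiv), THF, −78 °C; then 3, −78 °C to rt
Reagents that add atoms: none
Why: Horner–Wadsworth–Emmons olefination with a semi-stabilised benzylic phosphonate anion should favour the (E)-alkene through reversible addition and elimination, and the non-nucleophilic amide base at low temperature should spare the acetate.

**Step 4**
Reactants: 5 (E)-15-(4-methoxyphenyl)pentadec-14-en-1-yl acetate; 6 (E)-3-chloroacrylic acid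
Product: 8 13-[(2R,3R)-4-(chloromethyl)-3-(4-methoxyphenyl)-5-oxooxolan-2-yl]tridecyl acetate, via benzylic radical ester 7 (not isolated)
Conditions: 6 (2 equiv), 9-mesityl-10-methylacridinium ion-paired with a confined chiral BINOL-derived imidodiphosphorimidate anion (5 mol%; the antipode that gives 5R, found by screening), 2,4,6-triisopropylbenzenethiol (15 mol%), degassed CH2Cl2/toluene, 450 nm LEDs, −40 °C
Reagents that add atoms: none
Why: Proposed new method: a chiral-counteranion-directed polar radical crossover (3+2) annulation, whose closest known reaction types are the racemic acridinium-photocatalysed polar-radical-crossover lactone annulation of β-alkylstyrenes with unsaturated acids and the chiral-anion-directed photoredox cycloadditions of anethole-type radical cations. The excited acridinium should oxidise the anisyl alkene of 5 to a radical cation held in a contact ion pair with the chiral anion, acid 6 (hydrogen-bonded to that anion) should add to the non-benzylic alkene carbon (anti-Markovnikov, O1–C5 bond), and loss of a proton gives benzylic radical 7. Radical 7 should close the γ-lactone by 5-exo-trig attack on the α-carbon of the chloroacrylate (C3–C4 bond), the resulting α-chloroalkyl radical takes a hydrogen atom from the thiol, and the thiyl radical reoxidises the acridine radical, so the process is redox-neutral and all atoms of 5 and 6 end up in 8. The C5 stereocentre is set in the ion pair by the chiral anion, the C4 stereocentre is set by C5 through a cyclisation transition state that keeps the aryl group anti to the alkyl chain (4,5-trans), and the C3 centre is uncontrolled but erased in step 6. The step needs regioselective O-attack at C5, which the p-anisyl group secures by stabilising the C4 benzylic radical, and 5-exo instead of 6-endo closure, which the β-chlorine should favour by hindering the β-carbon while the hindered thiol avoids addition–elimination on 6. Alkene geometry is lost at the radical-cation and radical stages, so any minor Z-isomer in 5 should converge on the same product.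

**Step 5**
Reactants: 8 13-[(2R,3R)-4-(chloromethyl)-3-(4-methoxyphenyl)-5-oxooxolan-2-yl]tridecyl acetate
Product: 9 (2R,3S)-2-(13-acetoxytridecyl)-4-(chloromethyl)-5-oxooxolane-3-carboxylic acid
Conditions: RuCl3·xH2O (5 mol%), NaIO4 (15 equiv), EtOAc/MeCN/H2O, rt
Reagents that add atoms: sodium periodate [Na+].[O-]I(=O)(=O)=O (oxygen donor through catalytic RuO4); water O
Why: Ruthenium tetroxide degradation of an electron-rich aryl ring to a carboxylic acid (aryl as latent carboxyl) should leave the ipso carbon attached, so the C4 configuration is retained (the descriptor changes from R to S only through CIP priorities) while acetate, lactone and primary chloride are inert.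

**Step 6**
Reactants: 9 (2R,3S)-2-(13-acetoxytridecyl)-4-(chloromethyl)-5-oxooxolane-3-carboxylic acid
Product: 10 (2R,3S)-2-(13-acetoxytridecyl)-4-methylidene-5-oxooxolane-3-carboxylic acid (CNP0178400.1)
Conditions: DBU (2.5 equiv), CH2Cl2, 0 °C to rt; then 1 M HCl work-up
Reagents that add atoms: none
Why: E1cB-type dehydrochlorination (β-elimination) of the β-chloro lactone should give the exocyclic alkene from both C3 epimers, and because the acid is present as its carboxylate the C4–H is not acidified, so neither epimerisation nor migration of the double bond into the ring is expected.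

**Compound list**

1 | 1,14-tetradecanediol | OCCCCCCCCCCCCCCO | starting material
2 | 14-hydroxytetradecyl acetate | OCCCCCCCCCCCCCCOC(C)=O | intermediate
3 | 14-oxotetradecyl acetate | O=CCCCCCCCCCCCCCOC(C)=O | intermediate
4 | diethyl (4-methoxybenzyl)phosphonate | CCOP(=O)(Cc1ccc(OC)cc1)OCC | starting material
5 | (E)-15-(4-methoxyphenyl)pentadec-14-en-1-yl acetate | COc1ccc(/C=C/CCCCCCCCCCCCCOC(C)=O)cc1 | intermediate
6 | (E)-3-chloroacrylic acid | OC(=O)/C=C/Cl | starting material
7 | 15-acetoxy-2-{[(E)-3-chloroprop-2-enoyl]oxy}-1-(4-methoxyphenyl)pentadecyl radical, O-bearing carbon configured as in 8 | Cl/C=C/C(=O)O[C@H](CCCCCCCCCCCCCOC(C)=O)[CH]c1ccc(OC)cc1 | intermediate (not isolated)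
8 | 13-[(2R,3R)-4-(chloromethyl)-3-(4-methoxyphenyl)-5-oxooxolan-2-yl]tridecyl acetate (aryl trans to chain; epimers at the CH2Cl-bearing carbon) | ClCC1C(=O)O[C@H](CCCCCCCCCCCCCOC(C)=O)[C@H]1c2ccc(OC)cc2 | intermediate
9 | (2R,3S)-2-(13-acetoxytridecyl)-4-(chloromethyl)-5-oxooxolane-3-carboxylic acid (epimers at C-4) | ClCC1C(=O)O[C@H](CCCCCCCCCCCCCOC(C)=O)[C@H]1C(=O)O | intermediate
10 | (2R,3S)-2-(13-acetoxytridecyl)-4-methylidene-5-oxooxolane-3-carboxylic acid | C=C1C(=O)O[C@H](CCCCCCCCCCCCCOC(C)=O)[C@H]1C(=O)O | target

**Step count and risks**

Total step count: 6. Longest linear sequence: 6 steps (1 to 10).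

Steps most likely to fail:

Step 4 (Proposed new method). The risk is insufficient facial discrimination in the chiral ion pair, so that a racemic background annulation lowers the enantiomeric purity. Premature hydrogen-atom transfer to radical 7 (acyclic ester) or 6-endo closure with loss of chlorine are secondary leaks. The fallback uses known chemistry, sets out from 5 and 6 and returns at 9. The annulation is run under the established achiral conditions (9-mesityl-10-methylacridinium tetrafluoroborate 2.5 mol%, diphenyl disulfide 10 mol%, CH2Cl2, blue LEDs, rt) to give the racemic trans lactone rac-8 F1. The anisyl ring is degraded as in step 5 (RuCl3/NaIO4) to the racemic acid rac-9 F2. This is resolved by fractional crystallisation of the 1-phenylethylammonium salt F3 from EtOAc/heptane; the amine is taken as the enantiomer whose salt with the wanted acid proves the less soluble one. Partition between 1 M HCl and EtOAc releases enantiopure 9, which re-enters at step 6.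

Step 5. The risk is over-oxidation by RuO4 (attack on the tertiary C–H next to the ring or on the chain) or incomplete ring degradation that stalls at ring-opened fragments. The fallback sets out from 3 and returns at 9, and changes both the latent carboxyl and the way it is unveiled. Olefination of 3 as in step 3 with commercial diethyl (3,4-dimethoxybenzyl)phosphonate, CCOP(=O)(Cc1ccc(OC)c(OC)c1)OCC, should give (E)-15-(3,4-dimethoxyphenyl)pentadec-14-en-1-yl acetate F4, an even more easily oxidised styrene. Annulation with 6 as in step 4 should give the veratryl lactone 13-[(2R,3R)-4-(chloromethyl)-3-(3,4-dimethoxyphenyl)-5-oxooxolan-2-yl]tridecyl acetate F5. Exhaustive ozonolysis of the electron-rich ring (O3, CH2Cl2/MeOH, −78 °C; then H2O2/HCO2H work-up) gives 9 without a metal-oxo oxidant.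

Step 6. The risk is base-mediated migration of the new double bond into the ring (endocyclic butenolide) or conjugate addition of the amidine base to the methylene lactone. The fallback sets out from 9 and returns at 10 under essentially neutral conditions. Benzeneselenol (1.2 equiv) and Et3N (2.5 equiv) in THF at rt should give, by SN2 displacement of chloride (or elimination followed by conjugate addition, which converges), (2R,3S)-2-(13-acetoxytridecyl)-5-oxo-4-[(phenylselanyl)methyl]oxolane-3-carboxylic acid F6. Oxidation with 30% H2O2 in THF/CH2Cl2 at 0 °C to rt and selenoxide syn-elimination should deliver 10.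

**Further compounds**

F1 | step 4 | rac-8, racemic trans 13-[4-(chloromethyl)-3-(4-methoxyphenyl)-5-oxooxolan-2-yl]tridecyl acetate (both enantiomers drawn) | ClCC1C(=O)O[C@H](CCCCCCCCCCCCCOC(C)=O)[C@H]1c2ccc(OC)cc2.ClCC1C(=O)O[C@@H](CCCCCCCCCCCCCOC(C)=O)[C@@H]1c2ccc(OC)cc2
F2 | step 4 | rac-9, racemic trans 2-(13-acetoxytridecyl)-4-(chloromethyl)-5-oxooxolane-3-carboxylic acid (both enantiomers drawn) | ClCC1C(=O)O[C@H](CCCCCCCCCCCCCOC(C)=O)[C@H]1C(=O)O.ClCC1C(=O)O[C@@H](CCCCCCCCCCCCCOC(C)=O)[C@@H]1C(=O)O
F3 | step 4 | 1-phenylethylammonium (2R,3S)-2-(13-acetoxytridecyl)-4-(chloromethyl)-5-oxooxolane-3-carboxylate (one enantiomer of the amine, drawn without its configuration) | ClCC1C(=O)O[C@H](CCCCCCCCCCCCCOC(C)=O)[C@H]1C(=O)[O-].CC([NH3+])c1ccccc1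
F4 | step 5 | (E)-15-(3,4-dimethoxyphenyl)pentadec-14-en-1-yl acetate | COc1ccc(/C=C/CCCCCCCCCCCCCOC(C)=O)cc1OC
F5 | step 5 | 13-[(2R,3R)-4-(chloromethyl)-3-(3,4-dimethoxyphenyl)-5-oxooxolan-2-yl]tridecyl acetate | ClCC1C(=O)O[C@H](CCCCCCCCCCCCCOC(C)=O)[C@H]1c2ccc(OC)c(OC)c2
F6 | step 6 | (2R,3S)-2-(13-acetoxytridecyl)-5-oxo-4-[(phenylselanyl)methyl]oxolane-3-carboxylic acid | c2ccccc2[Se]CC1C(=O)O[C@H](CCCCCCCCCCCCCOC(C)=O)[C@H]1C(=O)O
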